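Both mirror-image substrates meet the same [free catalyst] and the same [coupling partner] at every moment, so, if each coupling is first order in its substrate, one number stays constant through a run. That number is the lifetimes lived by the left-handed substrate divided by those lived by the right-handed one, a lifetime being a fall by the factor e.

| flask | left-handed substrate | right-handed substrate | coupling partner | protic impurity | free catalyst | remark | time |
|---|---|---|---|---|---|---|---|
| north-east | 0.052 M | 0.052 M | 0.036 M | 2.6 mM | 0.52 mM | run made earlier |  |
| north-west | 0.052 M | 0.052 M | 0.16 M | 2.6 mM | 0.52 mM | run made earlier |  |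
| alpha | 0.052 M | 0.052 M | 0.0312 M | 2.60 mM | 0.52 mM |  | 12 min |
| gamma | 0.052 M | 0.052 M | 0.100 M | 2.60 mM | 0.52 mM |  | 12 min |

| run | time / min | right-handed substrate / % | left-handed substrate / % | left-handed product / % |
|---|---|---|---|---|
| north-east | 0.500 | 45.9 | 44.0 | 5.7 |
| north-east | 0.667 | 46.7 | 42.7 | 5.9 |
| north-east | 1.00 | 45.6 | 42.5 | 7.6 |
| north-east | 1.50 | 45.9 | 40.9 | 10.1 |
| north-east | 2.50 | 42.8 | 39.8 | 10.9 |
| north-east | 4.00 | 44.1 | 38.5 | 12.2 |
| north-east | 6.00 | 43.5 | 36.7 | 12.8 |
| north-west | 0.833 | 36.0 | 27.2 | 23.7 |
| north-west | 1.50 | 33.8 | 22.6 | 26.8 |
| north-west | 2.50 | 31.8 | 20.5 | 29.4 |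
| north-west | 3.00 | 31.2 | 18.7 | 29.8 |
| north-west | 4.00 | 30.2 | 18.8 | 31.2 |
| north-west | 5.00 | 30.2 | 17.5 | 32.6 |
| north-west | 6.00 | 29.7 | 18.1 | 32.5 |

(scatter of a reading: 0.5 percentage points)

- free catalyst is single-handed; left-handed substrate and right-handed substrate are mirror images of each other, charged as a racemate, each of them at the stated concentration
- an excess is the difference of the two amounts in percent of their sum
- an excess is below zero if the other one leads

- which one finishes higher in excess of right-handed substrate over left-handed substrate among what is left of the two ("neither" within 2 percentage points) (alpha / gamma / neither)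
- excess of right-handed substrate over left-handed substrate among what is left of the two at the end, alpha
- excess of right-handed substrate over left-handed substrate among what is left of the two at the end, gamma

Each substrate starts at half of the total, so the last north-west reading gives 1.02 lifetimes for the left-handed substrate and 0.521 for the right-handed. Their ratio is s = 1.95, the selectivity factor, and it lets me turn a count of lifetimes into an excess.

I start with the two couplings alone. The coupling partner is then the limiting reagent and is used to its end, so with s taken as 2 I reckon an excess of 12.1 % for alpha and 86.6 % for gamma.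

The readings refuse this, because the north-east run shows 19.8 % reacted at its last reading, less than the 34.6 % its partner allows, and its left-handed product goes from 12.2 % to 12.8 % over its last two readings. So I add a dying catalyst. The catalyst charge is equal in the runs and new flasks, so I let lifetimes grow in proportion to the partner charge from the north-east count of 0.309. That gives 6.52 % for alpha and 20.6 % for gamma.

Last comes partner wasted on other paths. The north-west count exceeds the north-east one by a factor of 3.30 for 4.44 times the partner, a power of 0.798. That power gives 6.71 % and 16.9 %. I commit to the middle of each pair: 6.62 % for alpha and 18.7 % for gamma.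

The forecast gives 7.5 % for alpha, above mine, and 20 % for gamma, naming gamma as higher, by “Interpolating with partner-dependent catalyst loss”.

The flask gives 6.91 % for alpha and 19.1 % for gamma, so gamma finishes higher. At 12.0 min, free catalyst stands at 5.72 % of its charge in alpha and 5.72 % in gamma.

    coupling partner + free catalyst + left-handed substrate → free catalyst + left-handed product (k = 360 L² mol⁻² s⁻¹)
    coupling partner + free catalyst + right-handed substrate → free catalyst + right-handed product (k = 180 L² mol⁻² s⁻¹)
    2 free catalyst → spent catalyst (k = 22.0 L mol⁻¹ s⁻¹)
    2 coupling partner → homo dimer (k = 0.0550 L mol⁻¹ s⁻¹)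
    coupling partner + protic impurity → quenched reagent (k = 2.40 L mol⁻¹ s⁻¹)

With s, the 46 % of left-handed substrate left in gamma reckons 67.2 % of the right-handed, and the flask holds 68 %. A neighbouring flask, gamma with 0.40 M of coupling partner, keeps 14 % of its left-handed substrate, so s reckons an excess of 44.5 %, and that flask gives 45.5 %.

All runs are simulated for an exercise; scatter was added.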